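**Assumption:** natural (2S)-pinocembrin and (S)-(+)-α-phellandrene of high ee (dill/elemi oil grade) are taken as purchasable chiral-pool materials.

## Retrosynthetic overview

1. The only skeletal disconnection is the aryl–allyl bond C6–C1'. It leads back to (S)-pinocembrin 1, used as its 7-O-silyl ether 2, and to the diene (S)-α-phellandrene 3.
2. Forward: light-gated protonation of 3 gives an allyl cation that 2 captures at C6, anti to the isopropyl group, to give 4. Desilylation then gives target 5.
3. No ring is formed. Rings A, B and C come intact from 1 (with C2), and the cyclohexene ring comes from 3 (with C6'). The one new stereocenter, C1', is set by the neighbouring C6'.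
4. O7 is capped because in free 1 both C6 and C8 flank the unchelated 7-OH. In 2 the chelated 5-OH is the only free hydroxyl and C6 is its only ortho position.

## Route

**Step 1**
Reactants: 1 (S)-pinocembrin
Product: 2 (2S)-7-{[tert-butyl(dimethyl)silyl]oxy}-5-hydroxy-2-phenyl-2,3-dihydro-4H-chromen-4-one
Conditions: TBSCl (1.05 equiv), imidazole (2.2 equiv), DMF, 0 °C to rt
Reagents that add atoms: tert-butyldimethylsilyl chloride (TBSCl), CC(C)(C)[Si](C)(C)Cl
Why: Selective phenol silylation: the 5-OH is locked in the hydrogen bond to the C4 carbonyl, so only the free, more acidic 7-OH reacts; imidazole is too weak a base to open ring C, so C2 is untouched and no stereocenter is formed.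

**Step 2**
Reactants: 2 (2S)-7-{[tert-butyl(dimethyl)silyl]oxy}-5-hydroxy-2-phenyl-2,3-dihydro-4H-chromen-4-one; 3 (S)-α-phellandrene, (5S)-2-methyl-5-(propan-2-yl)cyclohexa-1,3-diene
Product: 4 (2S)-7-{[tert-butyl(dimethyl)silyl]oxy}-5-hydroxy-6-[(1S,6S)-3-methyl-6-(propan-2-yl)cyclohex-2-en-1-yl]-2-phenyl-2,3-dihydro-4H-chromen-4-one
Conditions: 3-{2-[(E)-2-(2-hydroxyphenyl)ethenyl]-3,3-dimethyl-3H-indol-1-ium-1-yl}propane-1-sulfonate (merocyanine photoacid, 5 mol %), 425 nm LEDs, CH2Cl2/HFIP 9:1, 0 °C, Ar; 3 (1.3 equiv) added over 2 h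
Reagents that add atoms: none
Why: Proposed new method: a light-gated Friedel–Crafts hydroarylation in which blue light ring-closes the protonated merocyanine to its spiropyran and releases a sulfonic-acid proton into the HFIP medium (neither 2 nor 3 absorbs at 425 nm, so the diene is not ring-opened); this proton adds to C1 of diene 3 to give the tertiary/secondary allyl cation, and 2 attacks the secondary terminus (C4 of 3) on the face anti to the adjacent isopropyl group, which sets C1' as S (trans) while C6' is carried over from 3; attack is expected at C6 because it is the only position ortho to the one free, chelated hydroxyl (the site preference known from iodination of 5-hydroxy-7-alkoxyflavones), and the silyl group also blocks O-alkylation, a second alkylation at C8 and ether formation onto the new alkene; the proton lost on rearomatisation reopens the spiropyran, so strong acid exists only while the lamp is on and no co-product forms; the closest known reaction types are the Brønsted acid-catalysed coupling of α-phellandrene with resorcinols and metastable-photoacid-catalysed esterification and acetal chemistry, neither of which has been applied to diene hydroarylation.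

**Step 3**
Reactants: 4 (2S)-7-{[tert-butyl(dimethyl)silyl]oxy}-5-hydroxy-6-[(1S,6S)-3-methyl-6-(propan-2-yl)cyclohex-2-en-1-yl]-2-phenyl-2,3-dihydro-4H-chromen-4-one
Product: 5 (2S)-5,7-dihydroxy-6-[(1S,6S)-3-methyl-6-(propan-2-yl)cyclohex-2-en-1-yl]-2-phenyl-2,3-dihydro-4H-chromen-4-one
Conditions: KHF2 (2.5 equiv), MeOH, rt to 40 °C
Reagents that add atoms: none
Why: Fluoride-driven Si–O cleavage of a phenolic silyl ether under weakly acidic, non-basic conditions, which leave the alkene, the ketone and the base-sensitive flavanone C2 centre alone; no stereocenter is formed or touched.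

## Compound list

1 | (S)-pinocembrin, (2S)-5,7-dihydroxy-2-phenyl-2,3-dihydro-4H-chromen-4-one | O=C1C[C@@H](c2ccccc2)Oc2cc(O)cc(O)c21 | starting material
2 | (2S)-7-{[tert-butyl(dimethyl)silyl]oxy}-5-hydroxy-2-phenyl-2,3-dihydro-4H-chromen-4-one | CC(C)(C)[Si](C)(C)Oc1cc2c(c(O)c1)C(=O)C[C@@H](c1ccccc1)O2 | intermediate
3 | (S)-α-phellandrene, (5S)-2-methyl-5-(propan-2-yl)cyclohexa-1,3-diene | CC1=CC[C@H](C=C1)C(C)C | starting material
4 | (2S)-7-{[tert-butyl(dimethyl)silyl]oxy}-5-hydroxy-6-[(1S,6S)-3-methyl-6-(propan-2-yl)cyclohex-2-en-1-yl]-2-phenyl-2,3-dihydro-4H-chromen-4-one | CC1=C[C@@H](c2c(O[Si](C)(C)C(C)(C)C)cc3c(c2O)C(=O)C[C@@H](c2ccccc2)O3)[C@H](C(C)C)CC1 | intermediate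
5 | (2S)-5,7-dihydroxy-6-[(1S,6S)-3-methyl-6-(propan-2-yl)cyclohex-2-en-1-yl]-2-phenyl-2,3-dihydro-4H-chromen-4-one | CC1=C[C@@H](c2c(O)cc3c(c2O)C(=O)C[C@@H](c2ccccc2)O3)[C@H](C(C)C)CC1 | target

## Step count

Total steps: 3. Longest linear sequence: 3 (1 → 2 → 4 → 5).

## Steps most likely to fail

**Step 2 (the proposed new step).** There are three risks. The photo-released acid may be too weak or too slow to protonate the diene. Some attack may occur at C8. The allyl cation may lose a proton to achiral α-terpinene and re-enter, which erodes C6' and shows up as diastereomers because C2 is fixed. The fallback uses known chemistry and sets out from 2. Allylic Friedel–Crafts alkylation of 2 with the limonene-derived alcohol (1S,4R)-1-methyl-4-(prop-1-en-2-yl)cyclohex-2-en-1-ol F1 (BF3·OEt2 on Al2O3, CH2Cl2, rt, the standard cannabidiol-type coupling, which is known to keep the terpene stereocenter) gives (2S)-7-{[tert-butyl(dimethyl)silyl]oxy}-5-hydroxy-6-[(1R,6R)-3-methyl-6-(prop-1-en-2-yl)cyclohex-2-en-1-yl]-2-phenyl-2,3-dihydro-4H-chromen-4-one F2. This has the same spatial arrangement as 4; the descriptors change only through CIP priorities. Hydrogenation with RhCl(PPh3)3 and H2 (1 atm) in benzene/EtOH saturates only the 1,1-disubstituted alkene and comes back to the route at 4. Any C8 isomer is removed by chromatography at that stage.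

**Step 3.** The silyl ether sits next to the bulky C6 substituent and may cleave slowly. Forcing the reaction with basic fluoride would risk opening ring C through the 7-phenoxide and epimerising C2. The fallback changes the protecting group to one that is removed under neutral conditions and sets out from 1. Ac2O (1.1 equiv) in pyridine at 0 °C gives (2S)-5-hydroxy-4-oxo-2-phenyl-3,4-dihydro-2H-chromen-7-yl acetate F3. The step 2 conditions with 3 then give (2S)-5-hydroxy-6-[(1S,6S)-3-methyl-6-(propan-2-yl)cyclohex-2-en-1-yl]-4-oxo-2-phenyl-3,4-dihydro-2H-chromen-7-yl acetate F4; the coupling is expected to be slower on this less electron-rich ring. NH4OAc in MeOH/H2O at rt removes the aryl acetate and comes back to the route at 5.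

**Step 1.** This is the least risky step; possible problems are partial silylation at O5 or trace racemisation if the base is overdosed. The fallback drops the protecting group and sets out from 1. Coupling 1 directly with 3 under the step 2 conditions gives 5 together with its regioisomer (2S)-5,7-dihydroxy-8-[(1S,6S)-3-methyl-6-(propan-2-yl)cyclohex-2-en-1-yl]-2-phenyl-2,3-dihydro-4H-chromen-4-one F5, which is separated by chromatography. This route is two steps shorter, comes back at 5, and costs yield to the C8 isomer and to 6,8-bis-adducts.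

## Further compounds

F1 | step 2 | (1S,4R)-1-methyl-4-(prop-1-en-2-yl)cyclohex-2-en-1-ol | C[C@@]1(O)C=C[C@H](C(C)=C)CC1
F2 | step 2 | (2S)-7-{[tert-butyl(dimethyl)silyl]oxy}-5-hydroxy-6-[(1R,6R)-3-methyl-6-(prop-1-en-2-yl)cyclohex-2-en-1-yl]-2-phenyl-2,3-dihydro-4H-chromen-4-one | CC1=C[C@@H](c2c(O[Si](C)(C)C(C)(C)C)cc3c(c2O)C(=O)C[C@@H](c2ccccc2)O3)[C@H](C(C)=C)CC1
F3 | step 3 | (2S)-5-hydroxy-4-oxo-2-phenyl-3,4-dihydro-2H-chromen-7-yl acetate | CC(=O)Oc1cc2c(c(O)c1)C(=O)C[C@@H](c1ccccc1)O2
F4 | step 3 | (2S)-5-hydroxy-6-[(1S,6S)-3-methyl-6-(propan-2-yl)cyclohex-2-en-1-yl]-4-oxo-2-phenyl-3,4-dihydro-2H-chromen-7-yl acetate | CC1=C[C@@H](c2c(OC(C)=O)cc3c(c2O)C(=O)C[C@@H](c2ccccc2)O3)[C@H](C(C)C)CC1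
F5 | step 1 | (2S)-5,7-dihydroxy-8-[(1S,6S)-3-methyl-6-(propan-2-yl)cyclohex-2-en-1-yl]-2-phenyl-2,3-dihydro-4H-chromen-4-one | CC1=C[C@@H](c2c(O)cc(O)c3c2O[C@H](c2ccccc2)CC3=O)[C@H](C(C)C)CC1
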